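**Plan**
Retrosynthesis: the C4 methyl group is traced back to a C4 formyl group. The ring is then cut at O1–C5 and C4–C5, because C5 (the ring carbon carrying the 3,4,5-trimethoxyphenyl ring, flanked by O1 and C4) is an aldehyde carbon. The last cut is C2–C3.
This leaves 3,4,5-trimethoxybenzaldehyde, 3,4-dimethoxybenzaldehyde and a crotyl carbamate that supplies C3, its methyl group, C4 and the formyl carbon.
Forward: carbamoylation of crotyl alcohol; homoaldol addition to 3,4-dimethoxybenzaldehyde (C2–C3); closure of the only ring by (4+1) condensation with 3,4,5-trimethoxybenzaldehyde (O1–C5 and C4–C5); C4 equilibration; CHO to CH3.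
Stereochemistry: C2 and C3 come from the sparteine-controlled, anti-selective homoaldol reaction. C5 comes from the substrate-controlled ring closure (cis to the C2 aryl group). C4 comes from base equilibration of the formyl group onto the face of the C3 methyl group.

Key step: step 3

Assumption: the lithium complex that crystallises with (−)-sparteine is taken as (S)-configured and its exchange with Ti(OiPr)4 as inverting, which leads to the (3S,4S) adduct; if the sense proves opposite, (+)-sparteine takes its place.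
Remark on locants: all ring compounds carry the locants of the target (O1; C2 bears the 3,4-dimethoxyphenyl group; C3 the methyl group; C5 the 3,4,5-trimethoxyphenyl group).
Remark on C4: the ring closure is expected to place the formyl group first on the face of the two aryl groups, so the aldehyde with the formyl group cis to the C3 methyl group is reached by a separate equilibration (step 4).

Step 1
Reactants: 1 (E)-but-2-en-1-ol; 2 N,N-diisopropylcarbamoyl chloride
Product: 3 (E)-but-2-enyl N,N-diisopropylcarbamate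
Conditions: pyridine, 90 °C
Reagents that add atoms: none
Why: Acylation of the primary alcohol by the carbamoyl chloride with pyridine as base (O-carbamoylation); the alkene geometry is not touched.

Step 2
Reactants: 3 (E)-but-2-enyl N,N-diisopropylcarbamate; 4 3,4-dimethoxybenzaldehyde
Product: 7 (1Z,3S,4S)-4-(3,4-dimethoxyphenyl)-4-hydroxy-3-methylbut-1-enyl N,N-diisopropylcarbamate, via lithium sparteine complex 5 (not isolated), via allyltitanium triisopropoxide 6 (not isolated)
Conditions: n-BuLi, (−)-sparteine, pentane/cyclohexane, −78 °C (crystallisation); Ti(OiPr)4, −78 °C; 4, −78 °C to rt; aq. HCl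
Reagents that add atoms: none
Why: Sparteine-mediated α-lithiation with crystallisation-driven dynamic resolution gives the (S)-lithium complex 5, inverting transmetallation gives the (R)-allyltitanium 6, and its γ-addition to aldehyde 4 through a chair Zimmerman–Traxler transition state (aryl equatorial, carbamoyloxy axial) creates C3 and C4 as the (3S,4S)-anti pair together with the Z enol carbamate (homoaldol reaction of a metallated allyl carbamate).

Step 3
Reactants: 7 (1Z,3S,4S)-4-(3,4-dimethoxyphenyl)-4-hydroxy-3-methylbut-1-enyl N,N-diisopropylcarbamate; 8 3,4,5-trimethoxybenzaldehyde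
Product: 12 (2S,3S,4S,5R)-2-(3,4-dimethoxyphenyl)-3-methyl-5-(3,4,5-trimethoxyphenyl)tetrahydrofuran-4-carbaldehyde (formyl cis to both aryl groups, trans to the C3 methyl), via hemiacetal 9 (not isolated), via oxocarbenium ion 10 (not isolated), via ring-closed carbamoyloxycarbenium ion 11 (not isolated)
Conditions: BF3·OEt2, CH2Cl2, −78 to −20 °C; aq. NaHCO3
Reagents that add atoms: none
Why: BF3 turns the hemiacetal 9, formed from the C2 hydroxyl and aldehyde 8, into the (E)-oxocarbenium ion 10 (O1–C5); its cationic carbon is captured by the nucleophilic β-carbon of the (Z)-enol carbamate (C4–C5) in an intramolecular Mukaiyama/Prins-type addition, and the resulting cation 11 gives up its carbamoyl group as the carbamoyl fluoride to unveil the formyl group. The closest known reaction type is the Lewis-acid cyclocondensation of (Z)-anti-4-hydroxy-1-alkenyl carbamates with aldehydes to tetrahydrofuran-3-carbaldehydes. The tetrahydrofuran closes in a 5-(enol-exo)-endo-trig mode, which is workable because the cationic carbon lies inside the forming ring while the enol π bond lies outside it. C5 is set by an envelope transition state in which the C2 aryl and C3 methyl groups sit pseudoequatorial and the E cation places its aryl group cis to the C2 aryl group; C4 is set by the Z enol geometry, whose allylic 1,3-strain holds the C3–H bond in the enol plane so that the formyl group should emerge trans to the C3 methyl group and cis to the C5 aryl group. The step needs 2,5-cis selectivity and intact benzylic C–O bonds: the first rests on the C2/C3 stereocentres and the E cation geometry, the second on low temperature, a short reaction time and the weaker cation-stabilising power of the 3,4,5-trimethoxyphenyl group at C5, while the C4 configuration is corrected in step 4.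

Step 4
Reactants: 12 (2S,3S,4S,5R)-2-(3,4-dimethoxyphenyl)-3-methyl-5-(3,4,5-trimethoxyphenyl)tetrahydrofuran-4-carbaldehyde
Product: 14 (2S,3S,4R,5R)-2-(3,4-dimethoxyphenyl)-3-methyl-5-(3,4,5-trimethoxyphenyl)tetrahydrofuran-4-carbaldehyde (formyl cis to the C3 methyl, trans to the C5 aryl), via exocyclic enolate 13 (not isolated)
Conditions: DBU (cat.), CH2Cl2, rt
Reagents that add atoms: none
Why: Reversible enolisation by the amidine base (epimerisation of an α-stereocentre under thermodynamic control) should move the formyl group from the face it shares with both aryl groups to the face of the small C3 methyl group, while ring-opening β-elimination is held back because the C5–O1 bond lies close to the nodal plane of the exocyclic enolate 13, and any C4 epimer already present converges on the same aldehyde.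

Step 5
Reactants: 14 (2S,3S,4R,5R)-2-(3,4-dimethoxyphenyl)-3-methyl-5-(3,4,5-trimethoxyphenyl)tetrahydrofuran-4-carbaldehyde
Product: 15 [(2S,3S,4S,5R)-2-(3,4-dimethoxyphenyl)-3-methyl-5-(3,4,5-trimethoxyphenyl)tetrahydrofuran-4-yl]methanol
Conditions: NaBH4, MeOH, 0 °C
Reagents that add atoms: none
Why: Hydride addition to the aldehyde (NaBH4 reduction) at low temperature is faster than renewed enolisation, so the C4 arrangement is carried over (the descriptor changes only through the priority rules) and no other group reacts.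

Step 6
Reactants: 15 [(2S,3S,4S,5R)-2-(3,4-dimethoxyphenyl)-3-methyl-5-(3,4,5-trimethoxyphenyl)tetrahydrofuran-4-yl]methanol
Product: 16 [(2S,3S,4S,5R)-2-(3,4-dimethoxyphenyl)-3-methyl-5-(3,4,5-trimethoxyphenyl)tetrahydrofuran-4-yl]methyl 4-methylbenzenesulfonate
Conditions: TsCl, Et3N, DMAP (cat.), CH2Cl2, 0 °C to rt
Reagents that add atoms: p-toluenesulfonyl chloride, Cc1ccc(cc1)S(=O)(=O)Cl
Why: Sulfonylation of the primary alcohol (tosylation) with nucleophilic catalysis by DMAP turns the hydroxyl into a leaving group without touching a stereocentre.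

Step 7
Reactants: 16 [(2S,3S,4S,5R)-2-(3,4-dimethoxyphenyl)-3-methyl-5-(3,4,5-trimethoxyphenyl)tetrahydrofuran-4-yl]methyl 4-methylbenzenesulfonate
Product: 17 (2S,3S,4R,5R)-2-(3,4-dimethoxyphenyl)-3,4-dimethyl-5-(3,4,5-trimethoxyphenyl)tetrahydrofuran
Conditions: LiBHEt3, THF, 0 °C to rt
Reagents that add atoms: none
Why: SN2 displacement of the primary tosylate by hydride (reductive deoxygenation) leaves the C4 methyl group; the aryl ethers and the ring are inert and no stereocentre takes part.

**Compound list**
1 | (E)-but-2-en-1-ol | C/C=C/CO | starting material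
2 | N,N-diisopropylcarbamoyl chloride | CC(C)N(C(C)C)C(=O)Cl | starting material
3 | (E)-but-2-enyl N,N-diisopropylcarbamate | C/C=C/COC(=O)N(C(C)C)C(C)C | intermediate
4 | 3,4-dimethoxybenzaldehyde | COc1ccc(C=O)cc1OC | starting material
5 | (S,E)-1-lithiobut-2-enyl N,N-diisopropylcarbamate as its (−)-sparteine complex (ligand not drawn) | C/C=C/[C@H]([Li])OC(=O)N(C(C)C)C(C)C | intermediate
6 | (R,E)-1-(N,N-diisopropylcarbamoyloxy)but-2-enyltitanium triisopropoxide | C/C=C/[C@@H]([Ti](OC(C)C)(OC(C)C)OC(C)C)OC(=O)N(C(C)C)C(C)C | intermediate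
7 | (1Z,3S,4S)-4-(3,4-dimethoxyphenyl)-4-hydroxy-3-methylbut-1-enyl N,N-diisopropylcarbamate | COc1ccc([C@@H](O)[C@@H](C)/C=C\OC(=O)N(C(C)C)C(C)C)cc1OC | intermediate
8 | 3,4,5-trimethoxybenzaldehyde | COc1cc(C=O)cc(OC)c1OC | starting material
9 | hemiacetal of 7 with 8 (hemiacetal carbon unassigned) | COc1ccc([C@@H](OC(O)c2cc(OC)c(OC)c(OC)c2)[C@@H](C)/C=C\OC(=O)N(C(C)C)C(C)C)cc1OC | intermediate
10 | (E)-oxocarbenium ion from 9 (hydroxytrifluoroborate counter-ion not drawn) | COc1ccc([C@@H](/[O+]=C/c2cc(OC)c(OC)c(OC)c2)[C@@H](C)/C=C\OC(=O)N(C(C)C)C(C)C)cc1OC | intermediate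
11 | ring-closed O-carbamoyl oxocarbenium ion (counter-ion not drawn) | COc1ccc([C@@H]2[C@@H](C)[C@H](C=[O+]C(=O)N(C(C)C)C(C)C)[C@H](c3cc(OC)c(OC)c(OC)c3)O2)cc1OC | intermediate
12 | (2S,3S,4S,5R)-2-(3,4-dimethoxyphenyl)-3-methyl-5-(3,4,5-trimethoxyphenyl)tetrahydrofuran-4-carbaldehyde | COc1ccc([C@@H]2[C@@H](C)[C@H](C=O)[C@H](c3cc(OC)c(OC)c(OC)c3)O2)cc1OC | intermediate
13 | exocyclic C4 enolate of 12 (geometry unassigned, protonated DBU counter-ion not drawn) | COc1ccc([C@@H]2[C@@H](C)C(=C[O-])[C@H](c3cc(OC)c(OC)c(OC)c3)O2)cc1OC | intermediate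
14 | (2S,3S,4R,5R)-2-(3,4-dimethoxyphenyl)-3-methyl-5-(3,4,5-trimethoxyphenyl)tetrahydrofuran-4-carbaldehyde | COc1ccc([C@@H]2[C@@H](C)[C@@H](C=O)[C@H](c3cc(OC)c(OC)c(OC)c3)O2)cc1OC | intermediate
15 | [(2S,3S,4S,5R)-2-(3,4-dimethoxyphenyl)-3-methyl-5-(3,4,5-trimethoxyphenyl)tetrahydrofuran-4-yl]methanol | COc1ccc([C@@H]2[C@@H](C)[C@@H](CO)[C@H](c3cc(OC)c(OC)c(OC)c3)O2)cc1OC | intermediate
16 | [(2S,3S,4S,5R)-2-(3,4-dimethoxyphenyl)-3-methyl-5-(3,4,5-trimethoxyphenyl)tetrahydrofuran-4-yl]methyl 4-methylbenzenesulfonate | COc1ccc([C@@H]2[C@@H](C)[C@@H](COS(=O)(=O)c3ccc(C)cc3)[C@H](c4cc(OC)c(OC)c(OC)c4)O2)cc1OC | intermediate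
17 | (2S,3S,4R,5R)-2-(3,4-dimethoxyphenyl)-3,4-dimethyl-5-(3,4,5-trimethoxyphenyl)tetrahydrofuran | COc1ccc([C@H]2O[C@@H](c3cc(OC)c(OC)c(OC)c3)[C@H](C)[C@@H]2C)cc1OC | target

Total step count: 7. Longest linear sequence: 7 steps (1 to 17).

**Steps most likely to fail**

Step 3. Under BF3·OEt2 the electron-rich benzylic C–O bonds may ionise, with loss of configuration at C2 or C5 and arylation by-products, or the ring may close with poor facial selectivity at C5. The fallback sets out from 7 and 8 and comes back at 12. Aldehyde 8 is converted with trimethyl orthoformate and catalytic p-TsOH in MeOH into 5-(dimethoxymethyl)-1,2,3-trimethoxybenzene F1. Compounds 7 and F1 are then combined with catalytic TMSOTf in CH2Cl2 at −78 °C. Transacetalisation should give (1Z,3S,4S)-4-(3,4-dimethoxyphenyl)-4-[methoxy(3,4,5-trimethoxyphenyl)methoxy]-3-methylbut-1-enyl N,N-diisopropylcarbamate F2 in the flask. F2 ionises to the same cation 10 without a stoichiometric Lewis acid and closes through 11, the carbamoyl group ending on methanol.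

Step 4. The equilibrium at C4 may stop short of the wanted epimer, or enolisation of the β-alkoxy aldehyde may lead to ring-opening elimination or aldol self-condensation. The fallback sets out from 12 and comes back at 15, moving the equilibration to the ester oxidation level. Pinnick oxidation (NaClO2, NaH2PO4, 2-methyl-2-butene, t-BuOH/H2O) should give (2S,3S,4S,5R)-2-(3,4-dimethoxyphenyl)-3-methyl-5-(3,4,5-trimethoxyphenyl)tetrahydrofuran-4-carboxylic acid F3. MeI and K2CO3 in DMF should give its methyl ester, methyl (2S,3S,4S,5R)-2-(3,4-dimethoxyphenyl)-3-methyl-5-(3,4,5-trimethoxyphenyl)tetrahydrofuran-4-carboxylate F4. NaOMe in MeOH should equilibrate it to methyl (2S,3S,4R,5R)-2-(3,4-dimethoxyphenyl)-3-methyl-5-(3,4,5-trimethoxyphenyl)tetrahydrofuran-4-carboxylate F5, which cannot self-condense. LiAlH4 in THF at 0 °C then reduces F5 to 15.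

Step 2. The crystallisation-driven resolution of the lithium complex may be incomplete, or the complex may racemise before titanation, so that the adduct is formed with insufficient enantiomeric purity. The fallback sets out from 3 and 4 and comes back at 7, replacing asymmetric induction by resolution. Lithiation with n-BuLi and TMEDA in Et2O at −78 °C, exchange with Ti(OiPr)4 and addition of 4 should give 7 together with its enantiomer, (1Z,3R,4R)-4-(3,4-dimethoxyphenyl)-4-hydroxy-3-methylbut-1-enyl N,N-diisopropylcarbamate F6. Esterification of the mixture with (S)-2-methoxy-2-phenylacetic acid (DCC, DMAP, CH2Cl2, 0 °C) should give the (S)-2-methoxy-2-phenylacetate of 7 F7 and the (S)-2-methoxy-2-phenylacetate of the enantiomer F8. These diastereomers are separated by chromatography or crystallisation, and methanolysis of F7 (K2CO3, MeOH) returns 7 with the enol carbamate untouched.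

**Further compounds**
F1 | step 3 | 5-(dimethoxymethyl)-1,2,3-trimethoxybenzene | COC(OC)c1cc(OC)c(OC)c(OC)c1
F2 | step 3 | (1Z,3S,4S)-4-(3,4-dimethoxyphenyl)-4-[methoxy(3,4,5-trimethoxyphenyl)methoxy]-3-methylbut-1-enyl N,N-diisopropylcarbamate (acetal carbon unassigned) | COc1ccc([C@@H](OC(OC)c2cc(OC)c(OC)c(OC)c2)[C@@H](C)/C=C\OC(=O)N(C(C)C)C(C)C)cc1OC
F3 | step 4 | (2S,3S,4S,5R)-2-(3,4-dimethoxyphenyl)-3-methyl-5-(3,4,5-trimethoxyphenyl)tetrahydrofuran-4-carboxylic acid | COc1ccc([C@@H]2[C@@H](C)[C@H](C(=O)O)[C@H](c3cc(OC)c(OC)c(OC)c3)O2)cc1OC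
F4 | step 4 | methyl (2S,3S,4S,5R)-2-(3,4-dimethoxyphenyl)-3-methyl-5-(3,4,5-trimethoxyphenyl)tetrahydrofuran-4-carboxylate | COc1ccc([C@@H]2[C@@H](C)[C@H](C(=O)OC)[C@H](c3cc(OC)c(OC)c(OC)c3)O2)cc1OC
F5 | step 4 | methyl (2S,3S,4R,5R)-2-(3,4-dimethoxyphenyl)-3-methyl-5-(3,4,5-trimethoxyphenyl)tetrahydrofuran-4-carboxylate | COc1ccc([C@@H]2[C@@H](C)[C@@H](C(=O)OC)[C@H](c3cc(OC)c(OC)c(OC)c3)O2)cc1OC
F6 | step 2 | (1Z,3R,4R)-4-(3,4-dimethoxyphenyl)-4-hydroxy-3-methylbut-1-enyl N,N-diisopropylcarbamate | COc1ccc([C@H](O)[C@H](C)/C=C\OC(=O)N(C(C)C)C(C)C)cc1OC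
F7 | step 2 | (1S,2S,3Z)-4-(N,N-diisopropylcarbamoyloxy)-1-(3,4-dimethoxyphenyl)-2-methylbut-3-enyl (S)-2-methoxy-2-phenylacetate | COc1ccc([C@@H](OC(=O)[C@@H](OC)c2ccccc2)[C@@H](C)/C=C\OC(=O)N(C(C)C)C(C)C)cc1OC
F8 | step 2 | (1R,2R,3Z)-4-(N,N-diisopropylcarbamoyloxy)-1-(3,4-dimethoxyphenyl)-2-methylbut-3-enyl (S)-2-methoxy-2-phenylacetate | COc1ccc([C@H](OC(=O)[C@@H](OC)c2ccccc2)[C@H](C)/C=C\OC(=O)N(C(C)C)C(C)C)cc1OC
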